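At late times the delta flask holds 2.4 % of the charge as starting material against 17.6 % as target at 30.0 h, so from there on I watch target fall as a first-order tail.

the same everywhere: starting material 0.41 M

| flask | capture agent | remark | time |
|---|---|---|---|
| delta | 0.41 M | the very flask that is asked about, followed so far |  |
| epsilon | 0.82 M | run made earlier |  |
| flask | 0.410 M |  | 4.0 d |

- delta (time / h: target / %, starting material / %): 2.00: 5.2, 76.0; 6.00: 15.7, 45.8; 10.0: 17.9, 30.2; 15.0: 21.0, 16.2; 20.0: 20.7, 10.6; 30.0: 17.6, 2.4
- epsilon (time / h: target / %, starting material / %): 2.50: 8.4, 71.0; 8.00: 15.1, 34.8; 15.0: 16.9, 17.7; 20.0: 16.4, 12.3; 30.0: 12.9, 1.8; 40.0: 10.3, 2.9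

(readings scatter by 1 percentage point)

1. amount of target in percent of the starting material charged, at 10 h, 30 h, 2.5 d and 4.0 d

1. I read the tail rate as 0.0162 h⁻¹ in the delta flask and as 0.0233 h⁻¹ in the epsilon run from 20.0 h to 40.0 h, with capture agent at twice the charge; the epsilon reading is faster, but with a scatter of 1 percentage point on short spans I can't separate them, so I take their mean, 0.0197 h⁻¹.

2. Multiplying by the time left gives the tail number 1.30, the count of factors of e that target still loses between the last reading and the end.

3. Read off it, my estimate for target is 4.78 % at 4.0 d, and the same rate gives 9.73 % at 2.5 d; for 10 h and 30 h I keep the delta readings, 17.9 % and 17.6 %.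

4. One number carries a band, since the delta rate by itself gives 6.04 % at the end and the epsilon rate 3.78 %, and 80.0 % of the charge is unread at 30.0 h, so I watch whether any of it returns to target through the reversible steps.

The forecast gives 17.8 %, 18 %, 11 % and 6 %, above my tail at the last two times , with the remark “Capture agent depletion, or an isomer reservoir feeding back, could slow the decay slightly”.

The flask gives 19.2 %, 17.6 %, 9.87 % and 4.70 %.

    target → over-reaction product (k = 0.0364 h⁻¹)
    2 starting material → self-condensation product (k = 0.0503 M⁻¹ h⁻¹)
    open intermediate ⇌ target (K = 2.00, k = 1.09 h⁻¹)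
    open intermediate + capture agent → trapped intermediate (k = 0.129 M⁻¹ h⁻¹)
    starting material → open intermediate (k = 0.0996 h⁻¹)
    open intermediate ⇌ isomer of the product (K = 2.10, k = 0.422 h⁻¹)

From 30 h to 4.0 d the flask shows a tail number of 1.32 against my 1.30, and my number scaled to the epsilon span from 15.0 h to 30.0 h, two readings that did not go into it, turns 16.9 % into 12.6 % against the reading of 12.9 %. In the flask the balance of target turns, each step taken net: at 0.256 d it is made 3.26 times as fast as it is used up, and at 4.00 d its making is 0.436 of its using.

All runs are simulated with made-up constants.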